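**Retrosynthetic overview**
1. The last step is hydrogenolysis of four benzyl ethers; the 7-OMe of unit 1 is the only ether that stays.
2. Key disconnection: the pyranone of unit 2 is opened at O1''–C2'' and C2''–C3'' to a 2-hydroxydeoxybenzoin and 4-(benzyloxy)benzoyl chloride. The strategy rests on C3'' of this pyranone being bonded to C3' of ring B (C1'–C6', the phenol ring that carries unit 1 at C1'). The crowded C3'–C3'' bond is therefore carried from the start as the aryl–CH2 bond of 2-hydroxyphenylacetic acid, and the tetrasubstituted C2''=C3'' bond is made by condensation.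
3. The deoxybenzoin is made from the unit 1 arylacetic acid and 1,3,5-tris(benzyloxy)benzene by a mixed-anhydride Friedel–Crafts acylation, then chelation-directed debenzylation with BCl3. BF3·OEt2 with phloroglucinol is avoided because it would strip the benzyl ethers and let the ring B phenol close onto the ketone. BCl3 also frees the 5-OH of unit 1, which is carried free, esterified in passing in the key step and released by methanol in the same flask.
4. Unit 1 is built first: bromination, benzylation and formylation of the acid, Claisen–Schmidt condensation with monobenzylated 2',6'-dihydroxy-4'-methoxyacetophenone, then I2/DMSO cyclisation.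
5. Ring order: the benzene rings are bought; the pyranone of unit 1 is closed in step 6 and the pyranone of unit 2 in step 11.

Key step: step 11

Remark: the target has no stereocentre, and rotation about the C3'–C3'' bond is taken as free, so the route sets no stereochemistry.

**Route**

Step 1
Reactants: 1 2-hydroxyphenylacetic acid
Product: 2 2-(5-bromo-2-hydroxyphenyl)acetic acid
Conditions: NBS (1.0 equiv), MeCN, 0 °C to rt
Reagents that add atoms: N-bromosuccinimide, O=C1CCC(=O)N1Br
Why: Electrophilic aromatic bromination, in which the phenol directs the single bromine to the free para position (the future C1').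

Step 2
Reactants: 2 2-(5-bromo-2-hydroxyphenyl)acetic acid
Product: 3 benzyl 2-(2-benzyloxy-5-bromophenyl)acetate
Conditions: BnBr (2.3 equiv), K2CO3, DMF, rt
Reagents that add atoms: benzyl bromide, BrCc1ccccc1
Why: Williamson-type SN2 alkylation of the phenoxide and the carboxylate protects both in one operation and prevents lactonisation to the benzofuranone.

Step 3
Reactants: 3 benzyl 2-(2-benzyloxy-5-bromophenyl)acetate
Product: 4 benzyl 2-(2-benzyloxy-5-formylphenyl)acetate
Conditions: Pd(OAc)2 (1 mol%), di(1-adamantyl)-n-butylphosphine (3 mol%), TMEDA, CO/H2 (1:1, 5 bar), toluene, 100 °C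
Reagents that add atoms: carbon monoxide, [C-]#[O+]
Why: Palladium-catalysed reductive carbonylation (formylation) of an aryl bromide, in which zerovalent palladium inserts into C–Br, CO inserts and H2 cleaves the acyl–palladium bond, while the ester and the benzyl ethers are inert to this homogeneous catalyst.

Step 4
Reactants: 5 2',6'-dihydroxy-4'-methoxyacetophenone
Product: 6 1-(2-benzyloxy-6-hydroxy-4-methoxyphenyl)ethanone
Conditions: BnBr (1.05 equiv), K2CO3, acetone, reflux
Reagents that add atoms: benzyl bromide, BrCc1ccccc1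
Why: Williamson mono-O-benzylation that should stop after one ether, because the remaining phenol is locked in a hydrogen bond to the ketone.

Step 5
Reactants: 4 benzyl 2-(2-benzyloxy-5-formylphenyl)acetate; 6 1-(2-benzyloxy-6-hydroxy-4-methoxyphenyl)ethanone
Product: 8 2-[2-benzyloxy-5-[(E)-3-(2-benzyloxy-6-hydroxy-4-methoxyphenyl)-3-oxoprop-1-enyl]phenyl]acetic acid, via aldehyde acid 7 (not isolated)
Conditions: KOH (50% aq., excess), EtOH, rt; then 1 M HCl, 0 °C
Reagents that add atoms: potassium hydroxide, [K+].[OH-]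
Why: Saponification of the benzyl ester followed by Claisen–Schmidt aldol condensation of the non-enolisable aldehyde with the methyl ketone enolate, the E-alkene arising from E1cB loss of water; the carboxylate formed first cannot enolise and so does not compete.

Step 6
Reactants: 8 2-[2-benzyloxy-5-[(E)-3-(2-benzyloxy-6-hydroxy-4-methoxyphenyl)-3-oxoprop-1-enyl]phenyl]acetic acid
Product: 9 2-[2-benzyloxy-5-(5-benzyloxy-7-methoxy-4-oxo-4H-chromen-2-yl)phenyl]acetic acid
Conditions: I2 (10 mol%), DMSO, 120 °C
Reagents that add atoms: none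
Why: Iodine-catalysed oxidative cyclisation of a 2'-hydroxychalcone, in which the phenol adds to the enone (6-endo-trig) and the I2/DMSO couple removes two hydrogens to close the pyranone of unit 1; the arylacetic acid enolises too slowly to be iodinated in the short reaction time.

Step 7
Reactants: 10 phloroglucinol
Product: 11 1,3,5-tris(benzyloxy)benzene
Conditions: BnBr (3.3 equiv), K2CO3, DMF, rt to 60 °C
Reagents that add atoms: benzyl bromide, BrCc1ccccc1
Why: Threefold Williamson O-benzylation, run in DMF with a carbonate base to favour O- over C-alkylation.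

Step 8
Reactants: 9 2-[2-benzyloxy-5-(5-benzyloxy-7-methoxy-4-oxo-4H-chromen-2-yl)phenyl]acetic acid; 11 1,3,5-tris(benzyloxy)benzene
Product: 13 2-[2-benzyloxy-5-(5-benzyloxy-7-methoxy-4-oxo-4H-chromen-2-yl)phenyl]-1-[2,4,6-tris(benzyloxy)phenyl]ethanone, via mixed trifluoroacetic anhydride 12 (not isolated)
Conditions: TFAA (1.3 equiv), CH2Cl2, 0 °C; then 11 (1.5 equiv), 0 °C to rt
Reagents that add atoms: none
Why: Friedel–Crafts acylation through the mixed trifluoroacetic anhydride, which the symmetric and very electron-rich arene takes up without a Lewis acid, so only one regioisomer is possible and the benzyl ethers are not exposed to BF3·OEt2.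

Step 9
Reactants: 13 2-[2-benzyloxy-5-(5-benzyloxy-7-methoxy-4-oxo-4H-chromen-2-yl)phenyl]-1-[2,4,6-tris(benzyloxy)phenyl]ethanone
Product: 14 1-[2,4-bis(benzyloxy)-6-hydroxyphenyl]-2-[2-benzyloxy-5-(5-hydroxy-7-methoxy-4-oxo-4H-chromen-2-yl)phenyl]ethanone
Conditions: BCl3 (1 M in CH2Cl2, 2.2 equiv), CH2Cl2, −78 °C; then H2O
Reagents that add atoms: none
Why: Chelation-directed Lewis-acid ether cleavage, in which BCl3 binds each carbonyl together with one neighbouring benzyloxy oxygen and chloride removes those two benzyl groups, the boron left on the new phenolate and the ketone shielding the second flanking ether, while the unchelated benzyl ethers and the 7-OMe should survive at −78 °C.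

Step 10
Reactants: 15 4-(benzyloxy)benzoic acid
Product: 16 4-(benzyloxy)benzoyl chloride
Conditions: (COCl)2 (1.5 equiv), DMF (cat.), CH2Cl2, 0 °C to rt
Reagents that add atoms: oxalyl chloride, O=C(Cl)C(=O)Cl
Why: Standard acid chloride formation under DMF catalysis, mild enough to leave the benzyl ether untouched.

Step 11
Reactants: 14 1-[2,4-bis(benzyloxy)-6-hydroxyphenyl]-2-[2-benzyloxy-5-(5-hydroxy-7-methoxy-4-oxo-4H-chromen-2-yl)phenyl]ethanone; 16 4-(benzyloxy)benzoyl chloride
Product: 20 5,7-bis(benzyloxy)-2-[4-(benzyloxy)phenyl]-3-[2-benzyloxy-5-(5-hydroxy-7-methoxy-4-oxo-4H-chromen-2-yl)phenyl]-4H-chromen-4-one (tetra-O-benzyl ether of the target), via bis-aroyl ester 17 (not isolated), via triaryl 1,3-diketone 18 (not isolated), via chromone 5-O-aroyl ester 19 (not isolated)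
Conditions: 16 (3 equiv), K2CO3 (8 equiv), acetone, reflux; then MeOH, 40 °C
Reagents that add atoms: none
Why: K2CO3 deprotonates both chelated phenols of 14, which are O-aroylated to 17; the benzylic carbanion of the deoxybenzoin (stabilised by the ketone and by ring B) then takes the aroyl group from the neighbouring phenol ester through a six-membered transition state (Baker–Venkataraman O-to-C transfer), forming C2''–C3'' in 18. The freed phenoxide adds to the new aryl ketone (6-exo-trig) and water is lost by E1cB elimination, forming O1''–C2'' and the tetrasubstituted C2''=C3'' bond of 19. The closest known reaction is the one-pot K2CO3/acetone synthesis of 3-arylflavones from 2-hydroxydeoxybenzoins and aroyl chlorides. No stereocentre remains, since the labile stereocentre of 18 is destroyed on dehydration. The step needs C-aroylation and not enol O-aroylation at the benzylic carbon, which is secured by the double activation of that carbon and by intramolecular delivery of the acyl group; a condensation of this kind also tolerates the two ortho substituents at C3' that would slow a cross-coupling. The ester on the 5-OH of unit 1 has no enolisable carbon next to it, cannot rearrange, and is removed by the methanol/K2CO3 stage, which also cleaves any enol ester.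

Step 12
Reactants: 20 5,7-bis(benzyloxy)-2-[4-(benzyloxy)phenyl]-3-[2-benzyloxy-5-(5-hydroxy-7-methoxy-4-oxo-4H-chromen-2-yl)phenyl]-4H-chromen-4-one
Product: 21 3-[2-hydroxy-5-(5-hydroxy-7-methoxy-4-oxo-4H-chromen-2-yl)phenyl]-5,7-dihydroxy-2-(4-hydroxyphenyl)-4H-chromen-4-one (CNP0254254.0)
Conditions: H2 (1 atm), 10% Pd/C, THF/MeOH, rt
Reagents that add atoms: none
Why: Catalytic hydrogenolysis of the four aryl benzyl ethers, under which the conjugated chromone double bonds and the aryl methyl ether should not be reduced.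

**Compound list**
1 | 2-hydroxyphenylacetic acid | OC(=O)Cc1ccccc1O | starting material
2 | 2-(5-bromo-2-hydroxyphenyl)acetic acid | OC(=O)Cc1cc(Br)ccc1O | intermediate
3 | benzyl 2-(2-benzyloxy-5-bromophenyl)acetate | O=C(Cc1cc(Br)ccc1OCc1ccccc1)OCc1ccccc1 | intermediate
4 | benzyl 2-(2-benzyloxy-5-formylphenyl)acetate | O=Cc1ccc(OCc2ccccc2)c(CC(=O)OCc2ccccc2)c1 | intermediate
5 | 2',6'-dihydroxy-4'-methoxyacetophenone | COc1cc(O)c(C(C)=O)c(O)c1 | starting material
6 | 1-(2-benzyloxy-6-hydroxy-4-methoxyphenyl)ethanone | COc1cc(O)c(C(C)=O)c(OCc2ccccc2)c1 | intermediate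
7 | 2-(2-benzyloxy-5-formylphenyl)acetic acid (potassium salt in the flask, not isolated) | O=Cc1ccc(OCc2ccccc2)c(CC(=O)O)c1 | intermediate
8 | 2-[2-benzyloxy-5-[(E)-3-(2-benzyloxy-6-hydroxy-4-methoxyphenyl)-3-oxoprop-1-enyl]phenyl]acetic acid | COc1cc(O)c(C(=O)/C=C/c2ccc(OCc3ccccc3)c(CC(=O)O)c2)c(OCc2ccccc2)c1 | intermediate
9 | 2-[2-benzyloxy-5-(5-benzyloxy-7-methoxy-4-oxo-4H-chromen-2-yl)phenyl]acetic acid | COc1cc(OCc2ccccc2)c2c(=O)cc(-c3ccc(OCc4ccccc4)c(CC(=O)O)c3)oc2c1 | intermediate
10 | phloroglucinol | Oc1cc(O)cc(O)c1 | starting material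
11 | 1,3,5-tris(benzyloxy)benzene | c1ccc(COc2cc(OCc3ccccc3)cc(OCc3ccccc3)c2)cc1 | intermediate
12 | mixed anhydride of 9 with trifluoroacetic acid (not isolated) | COc1cc(OCc2ccccc2)c2c(=O)cc(-c3ccc(OCc4ccccc4)c(CC(=O)OC(=O)C(F)(F)F)c3)oc2c1 | intermediate
13 | 2-[2-benzyloxy-5-(5-benzyloxy-7-methoxy-4-oxo-4H-chromen-2-yl)phenyl]-1-[2,4,6-tris(benzyloxy)phenyl]ethanone | COc1cc(OCc2ccccc2)c2c(=O)cc(-c3ccc(OCc4ccccc4)c(CC(=O)c4c(OCc5ccccc5)cc(OCc5ccccc5)cc4OCc4ccccc4)c3)oc2c1 | intermediate
14 | 1-[2,4-bis(benzyloxy)-6-hydroxyphenyl]-2-[2-benzyloxy-5-(5-hydroxy-7-methoxy-4-oxo-4H-chromen-2-yl)phenyl]ethanone (key-step precursor) | COc1cc(O)c2c(=O)cc(-c3ccc(OCc4ccccc4)c(CC(=O)c4c(O)cc(OCc5ccccc5)cc4OCc4ccccc4)c3)oc2c1 | intermediate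
15 | 4-(benzyloxy)benzoic acid | OC(=O)c1ccc(OCc2ccccc2)cc1 | starting material
16 | 4-(benzyloxy)benzoyl chloride | O=C(Cl)c1ccc(OCc2ccccc2)cc1 | intermediate
17 | bis[4-(benzyloxy)benzoate] of 14, esterified at the 5-OH of unit 1 and at the ketone-flanking phenol (not isolated) | COc1cc(OC(=O)c2ccc(OCc3ccccc3)cc2)c2c(=O)cc(-c3ccc(OCc4ccccc4)c(CC(=O)c4c(OC(=O)c5ccc(OCc6ccccc6)cc5)cc(OCc5ccccc5)cc4OCc4ccccc4)c3)oc2c1 | intermediate
18 | 1-[2,4-bis(benzyloxy)-6-hydroxyphenyl]-3-[4-(benzyloxy)phenyl]-2-aryl-propane-1,3-dione, aryl = ring B carrying unit 1 as its 5-O-[4-(benzyloxy)benzoate] (racemic, labile CH; not isolated) | COc1cc(OC(=O)c2ccc(OCc3ccccc3)cc2)c2c(=O)cc(-c3ccc(OCc4ccccc4)c(C(C(=O)c4ccc(OCc5ccccc5)cc4)C(=O)c4c(O)cc(OCc5ccccc5)cc4OCc4ccccc4)c3)oc2c1 | intermediate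
19 | 5-O-[4-(benzyloxy)benzoyl] ester of 20 (not isolated) | COc1cc(OC(=O)c2ccc(OCc3ccccc3)cc2)c2c(=O)cc(-c3ccc(OCc4ccccc4)c(-c4c(-c5ccc(OCc6ccccc6)cc5)oc5cc(OCc6ccccc6)cc(OCc6ccccc6)c5c4=O)c3)oc2c1 | intermediate
20 | 5,7-bis(benzyloxy)-2-[4-(benzyloxy)phenyl]-3-[2-benzyloxy-5-(5-hydroxy-7-methoxy-4-oxo-4H-chromen-2-yl)phenyl]-4H-chromen-4-one (key-step product) | COc1cc(O)c2c(=O)cc(-c3ccc(OCc4ccccc4)c(-c4c(-c5ccc(OCc6ccccc6)cc5)oc5cc(OCc6ccccc6)cc(OCc6ccccc6)c5c4=O)c3)oc2c1 | intermediate
21 | 3-[2-hydroxy-5-(5-hydroxy-7-methoxy-4-oxo-4H-chromen-2-yl)phenyl]-5,7-dihydroxy-2-(4-hydroxyphenyl)-4H-chromen-4-one | COc1cc(O)c2c(=O)cc(-c3ccc(O)c(-c4c(-c5ccc(O)cc5)oc5cc(O)cc(O)c5c4=O)c3)oc2c1 | target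

**Step count and risks**
Total: 12 steps. Longest linear sequence: 9 steps (1, 2, 3, 5, 6, 8, 9, 11, 12) from 2-hydroxyphenylacetic acid.

Steps most likely to fail:

1. Step 11. The acyl transfer to the crowded benzylic carbon may stall at the phenol ester or be diverted to enol O-aroylation, and the cyclodehydration may stay incomplete. The fallback sets out from 14 and comes back at 20. Compound 14 is condensed with commercial 4-(benzyloxy)benzaldehyde (O=Cc1ccc(OCc2ccccc2)cc1; piperidine, EtOH, reflux), a Knoevenagel condensation followed by oxa-Michael ring closure, to give the racemic trans-2,3-diarylchroman-4-one F1. F1 is then dehydrogenated with DDQ (1,4-dioxane, reflux) to 20. The 5-OH of unit 1 stays free throughout, so no ester has to be cleaved.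

2. Step 8. The benzyloxy oxygen ortho to the side chain may attack the mixed anhydride, with loss of its benzyl group and lactonisation to a benzofuran-2-one, or the arene may be trifluoroacetylated instead. The fallback sets out from 9 and 11 and comes back at 13. Compound 9 is converted with oxalyl chloride (cat. DMF, CH2Cl2) into the acid chloride F2. Compound 11 is monobrominated with NBS (CH2Cl2, −78 °C to 0 °C) to 2-bromo-1,3,5-tris(benzyloxy)benzene F3. Bromine–lithium exchange (n-BuLi, THF, −78 °C) gives the aryllithium F4, and ZnCl2 converts it into the arylzinc chloride F5. Negishi acylation of F5 with F2 (Pd(PPh3)4, THF, 0 °C to rt) should give 13 with no acid present.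

3. Step 9. A second benzyl group flanking the ketone may be lost, or a benzyl cation may migrate onto the electron-rich ring. The fallback sets out from 13 and comes back at 14. Excess BCl3 (3.5 equiv, CH2Cl2, −78 °C to −20 °C) deliberately cleaves all three carbonyl-chelated ethers to the triol F6. Mono-O-benzylation (BnBr 1.0 equiv, K2CO3, acetone, 50 °C) then returns to 14: once one of the two ketone-flanking phenols is benzylated the other is held in the chelate, as in step 4, and the 5-OH of unit 1 is chelated as well.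

**Further compounds**
F1 | step 11 | trans-5,7-bis(benzyloxy)-2-[4-(benzyloxy)phenyl]-3-[2-benzyloxy-5-(5-hydroxy-7-methoxy-4-oxo-4H-chromen-2-yl)phenyl]chroman-4-one (racemic, one enantiomer drawn) | COc1cc(O)c2c(=O)cc(-c3ccc(OCc4ccccc4)c([C@@H]4C(=O)c5c(OCc6ccccc6)cc(OCc6ccccc6)cc5O[C@H]4c4ccc(OCc5ccccc5)cc4)c3)oc2c1
F2 | step 8 | 2-[2-benzyloxy-5-(5-benzyloxy-7-methoxy-4-oxo-4H-chromen-2-yl)phenyl]acetyl chloride | COc1cc(OCc2ccccc2)c2c(=O)cc(-c3ccc(OCc4ccccc4)c(CC(=O)Cl)c3)oc2c1
F3 | step 8 | 2-bromo-1,3,5-tris(benzyloxy)benzene | Brc1c(OCc2ccccc2)cc(OCc2ccccc2)cc1OCc1ccccc1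
F4 | step 8 | [2,4,6-tris(benzyloxy)phenyl]lithium | [Li]c1c(OCc2ccccc2)cc(OCc2ccccc2)cc1OCc1ccccc1
F5 | step 8 | chloro[2,4,6-tris(benzyloxy)phenyl]zinc | Cl[Zn]c1c(OCc2ccccc2)cc(OCc2ccccc2)cc1OCc1ccccc1
F6 | step 9 | 1-[4-benzyloxy-2,6-dihydroxyphenyl]-2-[2-benzyloxy-5-(5-hydroxy-7-methoxy-4-oxo-4H-chromen-2-yl)phenyl]ethanone | COc1cc(O)c2c(=O)cc(-c3ccc(OCc4ccccc4)c(CC(=O)c4c(O)cc(OCc5ccccc5)cc4O)c3)oc2c1
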